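**Plan**

1. Retrosynthesis (bicyclo[3.3.1]nonane locants): the C7 prenyl group is cut back to a C7 formyl group (carbon C10); then C1–C8 is cut together with a temporary C3–C10 aldol bond; then C5–C6; this leaves a flat hexasubstituted benzene, itself cut at aryl–CO, aryl–lavandulyl and aryl–prenyl.
2. Enabling feature: ring C1–C2–C3–C4–C5–C9, with oxygen on C2, C4 and C9 and the aroyl group on C3, is a dearomatized acylphloroglucinol. C5 and C1 are its two alkyl-bearing nucleophilic carbons flanking C9, and the bridge C6–C7–C8 is a 1,3-dielectrophile (allylic CH2, then the β-carbon of an enal) whose C7 formyl group can reach C3.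
3. Forward: phloroglucinol → arene 20 (prenyl by ortho-metalation, lavandulyl by Negishi coupling, aroyl by an anionic Fries shift that leaves O4 as the only free phenol) → dearomatization at C5 (step 11) → cyclohexanone ring by C1–C8 Michael closure and temporary adamantane cage by C3–C10 aldol (step 12) → cage reopened and C10 grown into the prenyl group (steps 13–16).
4. Stereochemistry: the side-chain centre comes from (R)-lavandulol; C5 from catalyst-controlled alkylation; C1 is relayed from C5 by the bridging geometry; the endo C7 centre is selected by the aldol cage and kept by retro-aldol trapping.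
5. Helpers: MOM ethers on O2 and O9 (direct the alkylation to C5, removed in step 12), the aldol cage (opened in step 13), the TIPS ether on the aroyl phenol (removed last).

Key step: step 12

Remark: (R)-(−)-lavandulol is assumed to be purchased as the single enantiomer. Locants C1–C9 are those of the target core (C1 prenyl bridgehead, C3 aroyl carbon, C5 lavandulyl bridgehead, C7 prenyl methine, C8 gem-dimethyl carbon, C9 bridging carbonyl); C10 is the carbon on C7 that ends as the prenyl CH2; O2, O4, O9 are the oxygens on C2, C4, C9. The same locants are used for the corresponding atoms of all precursors.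

**Route**

Step 1
Reactants: 1 (R)-lavandulol
Product: 2 (R)-lavandulyl iodide
Conditions: PPh3, imidazole, I2, CH2Cl2, 0 °C to rt
Reagents that add atoms: iodine, II
Why: Appel iodination is an SN2 displacement at the primary carbinol carbon and leaves the adjacent stereocentre untouched.

Step 2
Reactants: 3 3-hydroxybenzoic acid
Product: 5 3-[(triisopropylsilyl)oxy]benzoic acid, via bis-silylated ester 4 (not isolated)
Conditions: iPr3SiCl (2.2 equiv), imidazole, DMF, rt; then AcOH–THF–H2O, rt
Reagents that add atoms: chlorotriisopropylsilane, CC(C)[Si](Cl)(C(C)C)C(C)C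
Why: Exhaustive silylation followed by selective hydrolysis of the labile silyl ester (silyl ether protection) should leave the robust aryl silyl ether.

Step 3
Reactants: 6 2-bromo-3,3-diethoxyprop-1-ene
Product: 9 acetoxy acetal, via vinyllithium 7 (not isolated), via lithium alkoxide 8 (not isolated)
Conditions: n-BuLi, THF, −78 °C; acetone, −78 °C; Ac2O, −78 °C to rt
Reagents that add atoms: acetone, CC(C)=O; acetic anhydride, CC(=O)OC(C)=O
Why: Bromine–lithium exchange gives the acrolein α-anion equivalent, which adds 1,2 to acetone, and the tertiary lithium alkoxide is acetylated in the same flask.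

Step 4
Reactants: 9 acetoxy acetal
Product: 10 α-acetoxy enal (3-acetoxy-3-methyl-2-methylidenebutanal)
Conditions: oxalic acid (10% aq.), silica gel, CH2Cl2, rt
Reagents that add atoms: water, O
Why: Mild acid-catalysed acetal hydrolysis should spare the tertiary allylic acetate, whose ionization is disfavoured by the electron-poor alkene.

Step 5
Reactants: 11 phloroglucinol
Product: 12 3,5-bis(methoxymethoxy)phenol
Conditions: MeOCH2Cl (2.0 equiv), iPr2NEt, DMF, 0 °C to rt
Reagents that add atoms: chloromethyl methyl ether, COCCl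
Why: Williamson-type O-alkylation gives the bis-ether statistically; it is separated from the mono- and tris-ethers, which can be recycled.

Step 6
Reactants: 12 3,5-bis(methoxymethoxy)phenol
Product: 14 4-prenyl-3,5-bis(methoxymethoxy)phenol, via dilithio species 13 (not isolated)
Conditions: n-BuLi (2.2 equiv), TMEDA, THF, −20 to 0 °C; prenyl bromide, −78 °C to rt; AcOH quench
Reagents that add atoms: 1-bromo-3-methylbut-2-ene, CC(C)=CCBr
Why: Directed ortho-metalation should occur at the C–H between the two MOM ethers (future C1) while the lithium phenoxide is a spectator, and the aryllithium is alkylated by SN2 attack at the unhindered CH2 of prenyl bromide.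

Step 7
Reactants: 14 4-prenyl-3,5-bis(methoxymethoxy)phenol
Product: 15 2-iodo-4-prenyl-3,5-bis(methoxymethoxy)phenol
Conditions: N-iodosuccinimide (1.0 equiv), CH2Cl2, −40 °C, dark
Reagents that add atoms: N-iodosuccinimide, O=C1CCC(=O)N1I
Why: Electrophilic aromatic iodination ortho to the free hydroxyl (the two open ring positions are equivalent) should be much faster than iodination of the trisubstituted alkene.

Step 8
Reactants: 15 2-iodo-4-prenyl-3,5-bis(methoxymethoxy)phenol; 5 3-[(triisopropylsilyl)oxy]benzoic acid
Product: 16 iodoaryl ester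
Conditions: DCC, DMAP (cat.), CH2Cl2, 0 °C to rt
Reagents that add atoms: none
Why: Steglich esterification places the aroyl group on the oxygen (future O4) from which it will later migrate.

Step 9
Reactants: 16 iodoaryl ester; 2 (R)-lavandulyl iodide
Product: 18 lavandulyl aryl ester, via lavandulylzinc iodide 17 (not isolated)
Conditions: 2, Zn dust, LiCl, THF, 40 °C; then 16, Pd(OAc)2 (cat.), SPhos (cat.), THF, 45 °C
Reagents that add atoms: none
Why: Negishi sp2–sp3 coupling with a dialkylbiarylphosphine ligand should tolerate the di-ortho-substituted aryl iodide and the ester, and zinc insertion at the primary C–I bond does not involve the β stereocentre.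

Step 10
Reactants: 18 lavandulyl aryl ester
Product: 20 hydroxybenzophenone (arene), via ortho-lithiated ester 19 (not isolated)
Conditions: LiN(iPr)2 (1.5 equiv), THF, −78 to −20 °C; AcOH quench
Reagents that add atoms: none
Why: Anionic ortho-Fries rearrangement: the single aryl C–H, flanked by the ester oxygen and a MOM ether, is deprotonated and a 1,3 O→C acyl shift installs the aroyl group on C3 and leaves O4 as the only free phenol.

Step 11
Reactants: 20 hydroxybenzophenone (arene); 10 α-acetoxy enal
Product: 21 dearomatized dienone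
Conditions: N-(9-anthracenylmethyl)-O-allylcinchonidinium bromide (10 mol%), CsOH·H2O, 4 Å molecular sieves, toluene–CH2Cl2, −50 °C
Reagents that add atoms: none
Why: Phase-transfer-catalysed alkylative dearomatization (Michael addition at C5, then E1cB loss of acetate) should go to C5 because it is the alkyl-bearing carbon ortho to the only phenoxide and next to the paired cation, while the para carbon C1 is flanked by two MOM ethers; the new C5 stereocentre is set by the chiral ammonium ion pair (the pseudoenantiomeric cinchoninium salt is used if it proves to be the matched partner of the lavandulyl centre), and the minor C5 epimer is a separable diastereomer.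

Step 12
Reactants: 21 dearomatized dienone
Product: 24 caged aldol (adamantanol), via free triketone 22 (not isolated), via endo-aldehyde 23 (not isolated)
Conditions: 1 M aq. HCl–THF, 0 °C; extractive work-up and azeotropic drying; then LiN(SiMe3)2 (1.1 equiv), THF, −78 to 0 °C; AcOH quench
Reagents that add atoms: none
Why: Hydrolysis of the two vinylogous MOM acetals gives triketone 22, whose lithium enolate adds through the prenyl-bearing C1 to C8, the β,β-dimethyl terminus of the tethered alkylidene enal (intramolecular Michael addition); the remaining enolic proton is relayed to the new C7 aldehyde enolate, and C3 of the regenerated C2–C3–C4 triketone enolate then adds to the formyl carbon C10 (aldol) to give the lithium-chelated cage alkoxide. The closest known reaction type is the base-mediated alkylative dearomatization–annulation–aldol cascade of acylphloroglucinols with α-acetoxy enals that leads to bicyclo[3.3.1]nonane and adamantane cores. The C1–C8 bond closes the cyclohexanone ring C1–C8–C7–C6–C5–C9 in a 6-endo-trig Michael mode, and the C3–C10 bond closes a third six-membered ring in a 6-exo-trig aldol mode. C1 is dictated by C5, because the tether C6–C7–C8 can reach C1 only across the ring face that carries C6; C7 is set by thermodynamic selection, since the formyl group epimerizes through its enolate and only the endo epimer can reach C3 and be held in the cage; C3 follows from the cage and the C10 carbinol configuration is irrelevant. The step needs C1, not C3 or an enol oxygen, to attack C8: C3 is the hindered, aroyl-bearing central carbon of a tricarbonyl unit, oxygen adducts revert by retro-oxa-Michael reaction, and attack by C1 alone leaves the strongly stabilized triketone enolate, so the equilibria should drain to the C1–C8 bonded product, while one equivalent of lithium base keeps one proton for the relay and lithium chelation holds the aldolate closed.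

Step 13
Reactants: 24 caged aldol (adamantanol)
Product: 26 endo allylic alcohol, via dichlorocerium enolate aldehyde 25 (not isolated)
Conditions: CeCl3, CH2=CHMgBr (5 equiv), THF, −78 to −40 °C; aq. AcOH work-up
Reagents that add atoms: vinylmagnesium bromide, C=C[Mg]Br
Why: Retro-aldol fragmentation of the dichlorocerium alkoxide of 24 releases the cerium triketone enolate 25, which carries the free endo C7 aldehyde, and the weakly basic vinylcerium dichloride should capture that aldehyde by 1,2-addition before it can enolize, so C7 stays endo; the new carbinol centre is formed as a mixture and is removed in step 15.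

Step 14
Reactants: 26 endo allylic alcohol
Product: 27 endo allylic acetate
Conditions: Ac2O (1.3 equiv), DMAP (cat.), Et3N, CH2Cl2, 0 °C to rt; aq. NaHCO3–MeOH wash
Reagents that add atoms: acetic anhydride, CC(=O)OC(C)=O
Why: DMAP-catalysed acetylation of the secondary alcohol; any enol acetate of the triketone is an activated acyl donor that is relayed to the alcohol or cleaved in the mild basic wash.

Step 15
Reactants: 27 endo allylic acetate
Product: 28 endo C7-allyl compound
Conditions: Pd(OAc)2 (cat.), PBu3 (cat.), HCO2NH4, dioxane, 80 °C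
Reagents that add atoms: none
Why: Palladium-catalysed formate hydrogenolysis of the allylic acetate (Tsuji–Trost type) delivers hydride to the more substituted terminus of the π-allyl complex and gives the terminal alkene without touching C7; any intramolecular C- or O-allylation of the triketone is reversible, whereas hydride transfer is not.

Step 16
Reactants: 28 endo C7-allyl compound
Product: 29 O-silylated target
Conditions: second-generation Grubbs catalyst (cat.), 2-methyl-2-butene–CH2Cl2, 35 °C
Reagents that add atoms: 2-methyl-2-butene, CC=C(C)C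
Why: Olefin cross-metathesis converts the monosubstituted allyl alkene into the prenyl group; the trisubstituted prenyl alkenes and the α-branched 1,1-disubstituted isopropenyl group should react much more slowly.

Step 17
Reactants: 29 O-silylated target
Product: 30 target (CNP0103487.1)
Conditions: Bu4NF, AcOH (1:1), THF, 0 °C
Reagents that add atoms: none
Why: Buffered fluoride cleavage of the aryl silyl ether avoids the acid that would cyclize the C4 enol oxygen onto the isopropenyl group.

**Compound list**

1 | (R)-lavandulol, (2R)-5-methyl-2-(prop-1-en-2-yl)hex-4-en-1-ol | C=C(C)[C@@H](CC=C(C)C)CO | starting material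
2 | (R)-lavandulyl iodide, (3R)-3-(iodomethyl)-2,6-dimethylhepta-1,5-diene | C=C(C)[C@@H](CC=C(C)C)CI | intermediate
3 | 3-hydroxybenzoic acid | OC(=O)c1cccc(O)c1 | starting material
4 | triisopropylsilyl 3-[(triisopropylsilyl)oxy]benzoate (not isolated) | CC(C)[Si](OC(=O)c1cccc(O[Si](C(C)C)(C(C)C)C(C)C)c1)(C(C)C)C(C)C | intermediate
5 | 3-[(triisopropylsilyl)oxy]benzoic acid | OC(=O)c1cccc(O[Si](C(C)C)(C(C)C)C(C)C)c1 | intermediate
6 | 2-bromo-3,3-diethoxyprop-1-ene | CCOC(OCC)C(Br)=C | starting material
7 | (3,3-diethoxyprop-1-en-2-yl)lithium (not isolated) | [Li]C(=C)C(OCC)OCC | intermediate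
8 | lithium 3-(diethoxymethyl)-2-methylbut-3-en-2-olate (not isolated) | [Li]OC(C)(C)C(=C)C(OCC)OCC | intermediate
9 | 3-(diethoxymethyl)-2-methylbut-3-en-2-yl acetate | CC(=O)OC(C)(C)C(=C)C(OCC)OCC | intermediate
10 | 3-acetoxy-3-methyl-2-methylidenebutanal (α-acetoxy enal) | CC(=O)OC(C)(C)C(=C)C=O | intermediate
11 | phloroglucinol (benzene-1,3,5-triol) | Oc1cc(O)cc(O)c1 | starting material
12 | 3,5-bis(methoxymethoxy)phenol | COCOc1cc(O)cc(OCOC)c1 | intermediate
13 | lithium 4-lithio-3,5-bis(methoxymethoxy)phenolate (not isolated) | COCOc1cc(O[Li])cc(OCOC)c1[Li] | intermediate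
14 | 3,5-bis(methoxymethoxy)-4-(3-methylbut-2-en-1-yl)phenol | COCOc1cc(O)cc(OCOC)c1CC=C(C)C | intermediate
15 | 2-iodo-3,5-bis(methoxymethoxy)-4-(3-methylbut-2-en-1-yl)phenol | COCOc1cc(O)c(I)c(OCOC)c1CC=C(C)C | intermediate
16 | 2-iodo-3,5-bis(methoxymethoxy)-4-(3-methylbut-2-en-1-yl)phenyl 3-[(triisopropylsilyl)oxy]benzoate | COCOc1cc(OC(=O)c2cccc(O[Si](C(C)C)(C(C)C)C(C)C)c2)c(I)c(OCOC)c1CC=C(C)C | intermediate
17 | (R)-lavandulylzinc iodide (not isolated) | C=C(C)[C@@H](CC=C(C)C)C[Zn]I | intermediate
18 | 3,5-bis(methoxymethoxy)-2-[(2S)-5-methyl-2-(prop-1-en-2-yl)hex-4-en-1-yl]-4-(3-methylbut-2-en-1-yl)phenyl 3-[(triisopropylsilyl)oxy]benzoate (same spatial arrangement as in 1; the descriptor changes by priority only) | COCOc1cc(OC(=O)c2cccc(O[Si](C(C)C)(C(C)C)C(C)C)c2)c(C[C@H](CC=C(C)C)C(C)=C)c(OCOC)c1CC=C(C)C | intermediate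
19 | 6-lithio derivative of 18, lithiated at the ring carbon between the ester oxygen and a MOM ether (not isolated) | COCOc1c([Li])c(OC(=O)c2cccc(O[Si](C(C)C)(C(C)C)C(C)C)c2)c(C[C@H](CC=C(C)C)C(C)=C)c(OCOC)c1CC=C(C)C | intermediate
20 | {2-hydroxy-4,6-bis(methoxymethoxy)-3-[(2S)-5-methyl-2-(prop-1-en-2-yl)hex-4-en-1-yl]-5-(3-methylbut-2-en-1-yl)phenyl}{3-[(triisopropylsilyl)oxy]phenyl}methanone | COCOc1c(C(=O)c2cccc(O[Si](C(C)C)(C(C)C)C(C)C)c2)c(O)c(C[C@H](CC=C(C)C)C(C)=C)c(OCOC)c1CC=C(C)C | intermediate
21 | (6S)-6-(2-formyl-3-methylbut-2-en-1-yl)-3,5-bis(methoxymethoxy)-6-[(2S)-5-methyl-2-(prop-1-en-2-yl)hex-4-en-1-yl]-4-(3-methylbut-2-en-1-yl)-2-{3-[(triisopropylsilyl)oxy]benzoyl}cyclohexa-2,4-dien-1-one | O=C1C(C(=O)c2cccc(O[Si](C(C)C)(C(C)C)C(C)C)c2)=C(OCOC)C(CC=C(C)C)=C(OCOC)[C@@]1(CC(C=O)=C(C)C)C[C@H](CC=C(C)C)C(C)=C | intermediate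
22 | 3,5-dihydroxy analogue of 21, the free triketone drawn as its dienol tautomer (not isolated) | O=C1C(C(=O)c2cccc(O[Si](C(C)C)(C(C)C)C(C)C)c2)=C(O)C(CC=C(C)C)=C(O)[C@@]1(CC(C=O)=C(C)C)C[C@H](CC=C(C)C)C(C)=C | intermediate
23 | (1R,5R,7R)-7-formyl-4-hydroxy-8,8-dimethyl-1-(3-methylbut-2-en-1-yl)-5-[(2S)-lavandulyl]-3-{3-[(triisopropylsilyl)oxy]benzoyl}bicyclo[3.3.1]non-3-ene-2,9-dione, the 7-endo aldehyde (not isolated) | C=C(C)[C@@H](CC=C(C)C)C[C@@]12C[C@@H](C=O)C(C)(C)[C@@](CC=C(C)C)(C(=O)C(C(=O)c3cccc(O[Si](C(C)C)(C(C)C)C(C)C)c3)=C1O)C2=O | intermediate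
24 | 10-hydroxy-8,8-dimethyl-1-(3-methylbut-2-en-1-yl)-5-[(2S)-lavandulyl]-3-{3-[(triisopropylsilyl)oxy]benzoyl}adamantane-2,4,9-trione; C1, C3, C5, C7 as in the SMILES, C10 as a mixture of carbinol epimers | C=C(C)[C@@H](CC=C(C)C)C[C@]12C(=O)[C@@]3(C(=O)c4cccc(O[Si](C(C)C)(C(C)C)C(C)C)c4)C(=O)[C@@](CC=C(C)C)(C2=O)C(C)(C)[C@@H](C1)C3O | intermediate
25 | dichlorocerium enolate (cerium on O4) of the 7-endo aldehyde, formed by retro-aldol opening of the dichlorocerium alkoxide of 24 (not isolated) | C=C(C)[C@@H](CC=C(C)C)C[C@@]12C[C@@H](C=O)C(C)(C)[C@@](CC=C(C)C)(C(=O)C(C(=O)c3cccc(O[Si](C(C)C)(C(C)C)C(C)C)c3)=C1O[Ce](Cl)Cl)C2=O | intermediate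
26 | (1R,5R,7R)-4-hydroxy-7-(1-hydroxyprop-2-en-1-yl)-8,8-dimethyl-1-(3-methylbut-2-en-1-yl)-5-[(2S)-lavandulyl]-3-{3-[(triisopropylsilyl)oxy]benzoyl}bicyclo[3.3.1]non-3-ene-2,9-dione; side chain endo, carbinol epimers | C=C(C)[C@@H](CC=C(C)C)C[C@@]12C[C@@H](C(O)C=C)C(C)(C)[C@@](CC=C(C)C)(C(=O)C(C(=O)c3cccc(O[Si](C(C)C)(C(C)C)C(C)C)c3)=C1O)C2=O | intermediate
27 | acetate of 26 at the allylic hydroxyl | C=C(C)[C@@H](CC=C(C)C)C[C@@]12C[C@@H](C(OC(C)=O)C=C)C(C)(C)[C@@](CC=C(C)C)(C(=O)C(C(=O)c3cccc(O[Si](C(C)C)(C(C)C)C(C)C)c3)=C1O)C2=O | intermediate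
28 | (1R,5R,7R)-7-allyl-4-hydroxy-8,8-dimethyl-1-(3-methylbut-2-en-1-yl)-5-[(2S)-lavandulyl]-3-{3-[(triisopropylsilyl)oxy]benzoyl}bicyclo[3.3.1]non-3-ene-2,9-dione | C=C(C)[C@@H](CC=C(C)C)C[C@@]12C[C@@H](CC=C)C(C)(C)[C@@](CC=C(C)C)(C(=O)C(C(=O)c3cccc(O[Si](C(C)C)(C(C)C)C(C)C)c3)=C1O)C2=O | intermediate
29 | triisopropylsilyl ether of the target at the aroyl phenol | C=C(C)[C@@H](CC=C(C)C)C[C@@]12C[C@@H](CC=C(C)C)C(C)(C)[C@@](CC=C(C)C)(C(=O)C(C(=O)c3cccc(O[Si](C(C)C)(C(C)C)C(C)C)c3)=C1O)C2=O | intermediate
30 | (1R,5R,7R)-4-hydroxy-3-(3-hydroxybenzoyl)-8,8-dimethyl-1,7-bis(3-methylbut-2-en-1-yl)-5-[(2S)-5-methyl-2-(prop-1-en-2-yl)hex-4-en-1-yl]bicyclo[3.3.1]non-3-ene-2,9-dione | C=C(C)[C@@H](CC=C(C)C)C[C@@]12C[C@@H](CC=C(C)C)C(C)(C)[C@@](CC=C(C)C)(C(=O)C(C(=O)c3cccc(O)c3)=C1O)C2=O | target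

**Step count and risks**

Total step count: 17. Longest linear sequence: 13 steps (phloroglucinol 11 to target 30, steps 5–17).

Steps most likely to fail:

1. Step 11. The phenoxide may react through oxygen or through the para carbon C1 instead of the ortho carbon C5, and facial discrimination at C5 may be poor if catalyst and lavandulyl centre are mismatched. Fallback, from 20 back to the route at 24: both MOM ethers of 20 are removed (HCl, MeOH, 40 °C) to give the free acylphloroglucinol F1. F1 and 10 are then treated with LiN(SiMe3)2 (2 equiv) in THF at 0 °C, so that the polyanion undergoes alkylative dearomatization, Michael annulation and aldol closure in one flask and gives 24 directly. This route gives up control of which alkyl-bearing carbon is alkylated first and of the face; the regioisomeric cage and the C5-epimeric cage are constitutional isomers or diastereomers of 24 and would be removed by chromatography.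

2. Step 12. The C1–C8 closure may stall at reversible oxygen adducts, or the aldol lock may fail so that the formyl group equilibrates to the exo face. Fallback, from 21 back to the route at 26: 21 is unmasked as in step 12 and cyclized under equilibrating conditions (KN(SiMe3)2, THF, 65 °C), which should stop at the thermodynamic 7-exo aldehyde F2. F2 is converted with LiN(iPr)2 (2.2 equiv, THF, −78 °C) into its dianion, and the C7 aldehyde enolate is protonated kinetically with 2,6-di-tert-butyl-4-methylphenol at −78 °C from the open exo face (the endo face is covered by the C2–C3–C4 bridge), which should give 23. The cold solution of 23 is transferred at once onto the vinylcerium dichloride of step 13 to give 26.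

3. Step 10. Lateral deprotonation at the benzylic/allylic CH2 groups or attack of the amide on the ester may compete with ring metalation, so that the acyl shift does not take place. Fallback, from 18 back to the route at 20: the ester of 18 is cleaved with NaOMe in MeOH at 0 °C to give the phenol F3. F3 is formylated at its only free ring position, ortho to the hydroxyl (MgCl2, Et3N, paraformaldehyde, MeCN, reflux), to give the salicylaldehyde F4. The aryl Grignard reagent F5, made from (3-bromophenoxy)triisopropylsilane and Mg in THF, is added (2.2 equiv, −78 to 0 °C) to F4 to give the diol F6, and oxidation of the benzylic alcohol of F6 with MnO2 in CH2Cl2 gives 20.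

Further compounds
F1 | step 11 | {2,4,6-trihydroxy-3-[(2S)-lavandulyl]-5-(3-methylbut-2-en-1-yl)phenyl}{3-[(triisopropylsilyl)oxy]phenyl}methanone | Oc1c(C(=O)c2cccc(O[Si](C(C)C)(C(C)C)C(C)C)c2)c(O)c(C[C@H](CC=C(C)C)C(C)=C)c(O)c1CC=C(C)C
F2 | step 12 | 7-exo epimer of aldehyde 23 | C=C(C)[C@@H](CC=C(C)C)C[C@@]12C[C@H](C=O)C(C)(C)[C@@](CC=C(C)C)(C(=O)C(C(=O)c3cccc(O[Si](C(C)C)(C(C)C)C(C)C)c3)=C1O)C2=O
F3 | step 10 | 3,5-bis(methoxymethoxy)-2-[(2S)-lavandulyl]-4-(3-methylbut-2-en-1-yl)phenol | COCOc1cc(O)c(C[C@H](CC=C(C)C)C(C)=C)c(OCOC)c1CC=C(C)C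
F4 | step 10 | 2-hydroxy-4,6-bis(methoxymethoxy)-3-[(2S)-lavandulyl]-5-(3-methylbut-2-en-1-yl)benzaldehyde | COCOc1c(C=O)c(O)c(C[C@H](CC=C(C)C)C(C)=C)c(OCOC)c1CC=C(C)C
F5 | step 10 | {3-[(triisopropylsilyl)oxy]phenyl}magnesium bromide | Br[Mg]c1cccc(O[Si](C(C)C)(C(C)C)C(C)C)c1
F6 | step 10 | benzhydrol corresponding to ketone 20 (carbinol epimers) | COCOc1c(C(O)c2cccc(O[Si](C(C)C)(C(C)C)C(C)C)c2)c(O)c(C[C@H](CC=C(C)C)C(C)=C)c(OCOC)c1CC=C(C)C
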